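The ester of an unbranched C22 alcohol (C1 = OCH2, C22 = CH3) with 2,3-dihydroxybenzoic acid has one benzene ring and a free catechol (O2, O3). The key step exploits the heteroatom-free polymethylene run C2–C22, where an alkene placed anywhere is traceless after hydrogenation. C9 and C10 are two methylenes of like polarity. Disconnecting them at the alkene level gives odd C9 and C13 pieces. These are the even α-olefin feedstocks dec-9-en-1-ol and tetradec-1-ene, each minus one CH2. Cross-metathesis of dec-9-enyl 2,3-dihydroxybenzoate (one Mitsunobu step, catechol unprotected) with tetradec-1-ene expels ethene and forges C9=C10. Hydrogenation in the same flask then delivers the natural product directly.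

Key step: step 2

Assumption: the SMILES holds no stereocentre and no stereogenic double bond, so the target is achiral and the route needs no stereocontrol.

Step 1
Reactants: 1 2,3-dihydroxybenzoic acid; 2 dec-9-en-1-ol
Product: 3 dec-9-en-1-yl 2,3-dihydroxybenzoate
Conditions: 1 (1.2 equiv), PPh3 (1.2 equiv), DIAD (1.2 equiv), THF, 0 °C to rt
Reagents that add atoms: none
Why: Mitsunobu esterification: the carboxylic acid of 1 (pKa about 3) protonates the PPh3–DIAD betaine far ahead of the two phenols (pKa about 10, O2–H also tied to the carbonyl by a hydrogen bond), so only the carboxylate displaces the oxyphosphonium group at the primary C1 of 2, a chemoselectivity known for unprotected phenolic acids, and the remote alkene is inert.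

Step 2
Reactants: 3 dec-9-en-1-yl 2,3-dihydroxybenzoate; 4 tetradec-1-ene
Product: 6 gentiside J (docosyl 2,3-dihydroxybenzoate), via docos-9-enyl ester 5 (not isolated)
Conditions: Hoveyda–Grubbs II (2 mol %), AcOH (10 mol %), 4 (5 equiv), EtOAc, 40 °C, Ar sparge; then 10 % Pd/C, H2 (1 atm), same flask, 40 °C
Reagents that add atoms: none
Why: The Ru alkylidene engages the terminal alkenes of 3 (C9=C10) and 4 (C1=C2) in [2+2] cycloaddition/cycloreversion cycles through ruthenacyclobutanes, so that the two =CH2 termini leave as ethene and the two inner CH carbons, which have the same polarity and could not be joined by an ionic reaction, become C9=C10 of 5. The closest known reaction type is olefin cross-metathesis of two unhindered terminal (type I) alkenes, telescoped with heterogeneous hydrogenation in the same flask. No ring is closed and no stereocentre is made, and the E/Z ratio of 5 does not matter because Pd/C and H2 turn C9=C10 into the C9–C10 single bond of 6. The selectivity needed is cross- over homocoupling, which is statistical for this pair and is secured by the fivefold excess of cheap 4, by sweeping out ethene and by secondary metathesis of the homodimers, while the by-products carry no or two catechol ester heads and should therefore separate from 6 by polarity. The free catechol should be tolerated because the medium is neutral to slightly acidic, so that no catecholate can displace chloride on Ru, and because O2–H is held in a hydrogen bond to the ester carbonyl. Acetic acid and the low temperature should suppress Ru–H double-bond migration, which would otherwise blur the chain length, and the ester and the benzene ring are inert to Pd/C and H2 at 1 atm.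

Compound list
1 | 2,3-dihydroxybenzoic acid | O=C(O)c1cccc(O)c1O | starting material
2 | dec-9-en-1-ol | C=CCCCCCCCCO | starting material
3 | dec-9-en-1-yl 2,3-dihydroxybenzoate | C=CCCCCCCCCOC(=O)c1cccc(O)c1O | intermediate
4 | tetradec-1-ene | CCCCCCCCCCCCC=C | starting material
5 | docos-9-en-1-yl 2,3-dihydroxybenzoate (E/Z mixture, E isomer drawn, not isolated) | CCCCCCCCCCCC/C=C/CCCCCCCCOC(=O)c1cccc(O)c1O | intermediate
6 | gentiside J, docosyl 2,3-dihydroxybenzoate | CCCCCCCCCCCCCCCCCCCCCCOC(=O)c1cccc(O)c1O | target

Total step count: 2
Longest linear sequence: 2 steps (1 to 3 to 6)

Steps most likely to fail (the route has only two steps, so the two stages of step 2 are ranked separately):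

1. Step 2, metathesis stage.
- What may go wrong: the free catechol may chelate and deactivate the Ru carbene. Material may be lost statistically to homocoupling. The double bond may migrate before metathesis, which would spread the chain length.
- Fallback (sets out from 3, comes back at 6): the same C9–C10 bond is made by a polarity-differentiated Wittig olefination, which cannot homocouple and involves no metal hydride. Compound 3 is benzylated (BnBr, K2CO3, DMF, 60 °C) to dec-9-en-1-yl 2,3-bis(benzyloxy)benzoate F1. Lemieux–Johnson cleavage of its terminal alkene (cat. OsO4, NaIO4, 2,6-lutidine, dioxane/H2O) gives 9-oxononyl 2,3-bis(benzyloxy)benzoate F2. 1-Bromotridecane and PPh3 (MeCN, reflux) give tridecyl(triphenyl)phosphonium bromide F3. NaHMDS (THF, −78 °C) converts this into tridecylidene(triphenyl)phosphorane F4, and addition of F2 gives (Z)-docos-9-en-1-yl 2,3-bis(benzyloxy)benzoate F5. Hydrogenation (H2, Pd/C, EtOAc) saturates the alkene and cleaves both benzyl ethers in one operation to give 6.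

2. Step 2, hydrogenation stage.
- What may go wrong: Ru and NHC residues may poison the Pd surface, or the waxy product may coat the catalyst. Either would leave the saturation incomplete.
- Fallback (sets out from 5, comes back at 6): the metathesis mixture is worked up and 5 is isolated by chromatography. It is then reduced without any metal by diimide (TsNHNH2, NaOAc, DME/H2O, reflux, under N2). New compounds: none F0.

3. Step 1.
- What may go wrong: the phenol at C3 may be O-alkylated in competition, and the phosphine oxide may co-elute with the lipophilic ester.
- Fallback (sets out from 1 and 2, comes back at 3): the acyl group is activated instead of the alkyl group, by Fischer esterification (TsOH·H2O 10 mol %, toluene, Dean–Stark reflux). Under these conditions a phenol cannot be alkylated. New compounds: none F0.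

Further compounds
F1 | step 2 | dec-9-en-1-yl 2,3-bis(benzyloxy)benzoate | C=CCCCCCCCCOC(=O)c1cccc(OCc2ccccc2)c1OCc1ccccc1
F2 | step 2 | 9-oxononyl 2,3-bis(benzyloxy)benzoate | O=CCCCCCCCCOC(=O)c1cccc(OCc2ccccc2)c1OCc1ccccc1
F3 | step 2 | tridecyl(triphenyl)phosphonium bromide | CCCCCCCCCCCCC[P+](c1ccccc1)(c1ccccc1)c1ccccc1.[Br-]
F4 | step 2 | tridecylidene(triphenyl)phosphorane | CCCCCCCCCCCCC=P(c1ccccc1)(c1ccccc1)c1ccccc1
F5 | step 2 | (Z)-docos-9-en-1-yl 2,3-bis(benzyloxy)benzoate | CCCCCCCCCCCC/C=C\CCCCCCCCOC(=O)c1cccc(OCc2ccccc2)c1OCc1ccccc1
F0 | step 2 | none | none
F0 | step 1 | none | none
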